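**Retrosynthetic overview**
1. Arecatannin B1 ⇐ global hydrogenolysis of a tridecabenzyl monobromo trimer ⇐ Friedel–Crafts union of an epicatechin C4 electrophile (upper unit) with C8 of a middle–lower dimer.
2. Dimer ⇐ one-carbon ring expansion of a 2-aryl-2,3-dihydrobenzofuran-3-carbaldehyde. The furan ring becomes the pyran ring of the middle unit (O1–C2–C3–C4–C4a–C8a), and the C4 cation formed is captured by C6 of an 8-bromocatechin ether. This sets C3, C4 and the 4→6 bond.
3. Aldehyde ⇐ (+)-catechin by C4 hydroxylation and semipinacol ring contraction. Catechin C4 becomes the formyl carbon (later C3–OH) and catechin C3 becomes C4, so a 2,3-trans unit is rebuilt as the 2,3-cis-3,4-trans unit.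
4. Enabling feature: C4 of the middle unit sits on C4a of a phloroglucinol-type ring A (oxygen on C5, C7 and C8a) next to the C3 carbinol. The C3–OH/C4–aryl pair is therefore a masked formyl group beside an exceptionally stabilised benzylic cation, and C2 (bearing O1 and ring B) is a good migrating group.
5. Ring order: rings A and B of all units and ring C of the upper and lower units come intact from epicatechin and catechin; ring C of the middle unit is the only ring made, in step 7.

Key step: step 7

Assumption: DDQ hydration of the catechin 3-mesylate is taken to give mainly the 4β (3,4-cis) alcohol; the 4α epimer has the same antiperiplanar C3–OMs/C4–C4a arrangement and should give the same aldehyde. Flavan numbering is used for flavans, benzofuran numbering for the aldehyde.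

**Step 1**
Reactants: 1 (+)-catechin
Product: 2 5,7,3',4'-tetra-O-benzylcatechin
Conditions: BnBr, K2CO3, DMF, 0 °C → rt
Reagents that add atoms: benzyl bromide, BrCc1ccccc1
Why: Williamson ether synthesis in which K2CO3 deprotonates only the four phenols, so the secondary 3-OH stays free and no stereocentre is touched.

**Step 2**
Reactants: 2 5,7,3',4'-tetra-O-benzylcatechin
Product: 3 8-bromo-5,7,3',4'-tetra-O-benzylcatechin
Conditions: NBS, CH2Cl2, −40 → 0 °C
Reagents that add atoms: N-bromosuccinimide, O=C1CCC(=O)N1Br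
Why: Electrophilic aromatic bromination, for which C8 (ortho to O1 and to the 7-benzyloxy group) is the most reactive position of benzylated flavan-3-ols.

**Step 3**
Reactants: 3 8-bromo-5,7,3',4'-tetra-O-benzylcatechin
Product: 4 8-bromo-3,5,7,3',4'-penta-O-benzylcatechin
Conditions: NaH, BnBr, DMF, 0 °C → rt
Reagents that add atoms: benzyl bromide, BrCc1ccccc1
Why: Williamson ether synthesis on the alkoxide, which caps the 3-OH so that it cannot add to the activated aldehyde in step 7.

**Step 4**
Reactants: 2 5,7,3',4'-tetra-O-benzylcatechin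
Product: 5 5,7,3',4'-tetra-O-benzylcatechin 3-O-methanesulfonate
Conditions: MsCl, Et3N, DMAP (cat.), CH2Cl2, 0 °C
Reagents that add atoms: methanesulfonyl chloride, CS(=O)(=O)Cl
Why: O-sulfonylation of the secondary alcohol with retention at C3, which places an equatorial leaving group antiperiplanar to the C4–C4a bond.

**Step 5**
Reactants: 5 5,7,3',4'-tetra-O-benzylcatechin 3-O-methanesulfonate
Product: 6 (2R,3S,4S)-4-hydroxy-5,7,3',4'-tetra-O-benzylflavan-3-yl methanesulfonate (4β-OH, 3,4-cis)
Conditions: DDQ, CH2Cl2/H2O, 0 °C → rt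
Reagents that add atoms: water, O
Why: DDQ benzylic oxidation (hydride abstraction at C4, which is activated by ring A and O1, then hydration), in which water should enter from the β face, opposite to the α-aryl group on C2.

**Step 6**
Reactants: 6 (2R,3S,4S)-4-hydroxy-5,7,3',4'-tetra-O-benzylflavan-3-yl methanesulfonate
Product: 8 (2S,3S)-4,6-bis(benzyloxy)-2-[3,4-bis(benzyloxy)phenyl]-2,3-dihydro-1-benzofuran-3-carbaldehyde (trans), via diethylaluminium alkoxide 7 (not isolated)
Conditions: Et3Al, CH2Cl2, −78 → −40 °C; aq. KNaC4H4O6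
Reagents that add atoms: none
Why: Semipinacol rearrangement of a 2-sulfonyloxy alcohol promoted by an aluminium alkyl, in which the electron-rich aryl carbon C4a of 7 migrates from C4 to C3 with inversion at C3 while C4 becomes the formyl group, so the pyran contracts to the trans-dihydrofuran and C2 is untouched.

**Step 7**
Reactants: 8 (2S,3S)-4,6-bis(benzyloxy)-2-[3,4-bis(benzyloxy)phenyl]-2,3-dihydro-1-benzofuran-3-carbaldehyde; 4 8-bromo-3,5,7,3',4'-penta-O-benzylcatechin
Product: 10 5,7,3',4'-tetra-O-benzylepicatechin-(4β→6)-8-bromo-3,5,7,3',4'-penta-O-benzylcatechin (3-OH of the upper unit free), via ring-expanded zwitterion 9 (not isolated)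
Conditions: 4 (2 equiv), BF3·OEt2 (0.5 equiv), 4 Å molecular sieves, CH2Cl2, −78 → −30 °C; aq. NaHCO3
Reagents that add atoms: none
Why: Proposed new method: BF3 binds the formyl oxygen of 8 and the benzofuran C2–C3 bond migrates from C3 to the formyl carbon, so that benzofuran C2, the formyl carbon and benzofuran C3 become flavan C2, C3 and C4; zwitterion 9 carries a C4 cation that is stabilised by the 5,7-dibenzyloxy ring A and O1 far better than the BF3-bound aldehyde, and it is captured by C6 of 4 in a Friedel–Crafts alkylation, all atoms of 8 and 4 ending up in 10. The closest known reaction types are the acid-catalysed aldehyde–ketone (pinacol-type) 1,2-shift, here intercepted before the hydride shift that would give the ketone, and the BF3-mediated coupling of flavan-3,4-diols with flavan-3-ols, which runs through the same kind of 3-oxygenated flavan-4-yl cation without ketone formation. The pyran ring is closed not by cyclisation but by a suprafacial 1,2-shift of C2 with retention (five- to six-membered ring expansion). C2 is carried over from 8, and C3 is set by the face of the formyl group that C2 reaches: in the reactive rotamer the BF3-bound oxygen points away from ring A and its peri benzyloxy group (roughly anti to the C3–C3a bond, formyl hydrogen over ring A), which from the trans aldehyde should give the 2,3-cis arrangement. C4 is set by attack of 4 on the β face, anti to the C3 oxygen and the C2 aryl group, as in couplings of epicatechin-type cations (3,4-trans). The step needs migration of C2 in preference to hydride or the ring A carbon (favoured by the O1/aryl substitution of C2, by the benzylic cation that only this shift produces together with ring enlargement, and by the absence of base that could drain a hydride-shifted cation to a benzofuran), C6 regioselectivity in 4 (secured by bromine on C8) and suppression of self-alkylation by ring A of 8 or 10 (excess of 4).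

**Step 8**
Reactants: 11 (−)-epicatechin
Product: 12 5,7,3',4'-tetra-O-benzylepicatechin
Conditions: BnBr, K2CO3, DMF, 0 °C → rt
Reagents that add atoms: benzyl bromide, BrCc1ccccc1
Why: Williamson ether synthesis of the four phenols only, the aliphatic 3-OH and both stereocentres staying untouched.

**Step 9**
Reactants: 12 5,7,3',4'-tetra-O-benzylepicatechin
Product: 13 (2R,3R,4S)-4-(2-ethoxyethoxy)-5,7,3',4'-tetra-O-benzylflavan-3-ol (4β ether, 3,4-trans)
Conditions: DDQ, 2-ethoxyethanol, CH2Cl2, rt
Reagents that add atoms: 2-ethoxyethanol, CCOCCO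
Why: DDQ benzylic oxidation in the presence of an alcohol, in which hydride abstraction at C4 is followed by entry of 2-ethoxyethanol on the β face, anti to the 3-OH and the 2-aryl group.

**Step 10**
Reactants: 10 5,7,3',4'-tetra-O-benzylepicatechin-(4β→6)-8-bromo-3,5,7,3',4'-penta-O-benzylcatechin; 13 (2R,3R,4S)-4-(2-ethoxyethoxy)-5,7,3',4'-tetra-O-benzylflavan-3-ol
Product: 15 5,7,3',4'-tetra-O-benzylepicatechin-(4β→8)-5,7,3',4'-tetra-O-benzylepicatechin-(4β→6)-8-bromo-3,5,7,3',4'-penta-O-benzylcatechin, via flavan-4-ylium triflate 14 (not isolated)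
Conditions: Me3SiOSO2CF3 (0.2 equiv), CH2Cl2, −78 °C, slow addition of 13
Reagents that add atoms: none
Why: Lewis-acid-promoted Friedel–Crafts interflavan coupling in which cation 14 is attacked on its β face (anti to 3-OH and 2-aryl) by C8 of the upper unit of 10, the most nucleophilic free arene position, since C8 of the lower unit is blocked by bromine and C6 of the upper unit is flanked by two benzyloxy groups and the C4 substituent.

**Step 11**
Reactants: 15 protected trimer
Product: 16 arecatannin B1, epicatechin-(4β→8)-epicatechin-(4β→6)-catechin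
Conditions: H2 (1 atm), Pd(OH)2/C, Et3N, THF/MeOH/H2O, rt
Reagents that add atoms: none
Why: Heterogeneous catalytic hydrogenolysis cleaves the thirteen benzyl ethers and the aryl C–Br bond (Et3N takes up HBr) without touching the stereocentres or the interflavan bonds.

**Compound list**
1 | (+)-catechin, (2R,3S) | Oc1cc(O)c2c(c1)O[C@H](c1ccc(O)c(O)c1)[C@@H](O)C2 | starting material
2 | 5,7,3',4'-tetra-O-benzylcatechin, (2R,3S) | O[C@H]1Cc2c(OCc3ccccc3)cc(OCc3ccccc3)cc2O[C@@H]1c1ccc(OCc2ccccc2)c(OCc2ccccc2)c1 | intermediate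
3 | 8-bromo-5,7,3',4'-tetra-O-benzylcatechin | O[C@H]1Cc2c(OCc3ccccc3)cc(OCc3ccccc3)c(Br)c2O[C@@H]1c1ccc(OCc2ccccc2)c(OCc2ccccc2)c1 | intermediate
4 | 8-bromo-3,5,7,3',4'-penta-O-benzylcatechin | O(Cc1ccccc1)[C@H]1Cc2c(OCc3ccccc3)cc(OCc3ccccc3)c(Br)c2O[C@@H]1c1ccc(OCc2ccccc2)c(OCc2ccccc2)c1 | intermediate
5 | 5,7,3',4'-tetra-O-benzylcatechin 3-O-methanesulfonate, (2R,3S) | CS(=O)(=O)O[C@H]1Cc2c(OCc3ccccc3)cc(OCc3ccccc3)cc2O[C@@H]1c1ccc(OCc2ccccc2)c(OCc2ccccc2)c1 | intermediate
6 | (2R,3S,4S)-4-hydroxy-5,7,3',4'-tetra-O-benzylflavan-3-yl methanesulfonate | CS(=O)(=O)O[C@H]1[C@@H](O)c2c(OCc3ccccc3)cc(OCc3ccccc3)cc2O[C@@H]1c1ccc(OCc2ccccc2)c(OCc2ccccc2)c1 | intermediate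
7 | diethylaluminium C4-alkoxide of 6 (not isolated) | CS(=O)(=O)O[C@H]1[C@@H](O[Al](CC)CC)c2c(OCc3ccccc3)cc(OCc3ccccc3)cc2O[C@@H]1c1ccc(OCc2ccccc2)c(OCc2ccccc2)c1 | intermediate
8 | (2S,3S)-4,6-bis(benzyloxy)-2-[3,4-bis(benzyloxy)phenyl]-2,3-dihydro-1-benzofuran-3-carbaldehyde (trans) | O=C[C@@H]1[C@@H](c2ccc(OCc3ccccc3)c(OCc3ccccc3)c2)Oc2cc(OCc3ccccc3)cc(OCc3ccccc3)c21 | intermediate
9 | (2R,3R)-5,7-bis(benzyloxy)-2-[3,4-bis(benzyloxy)phenyl]-3-(trifluoroborato-oxy)flavan-4-ylium zwitterion, 2,3-cis (not isolated) | F[B-](F)(F)O[C@@H]1[CH+]c2c(OCc3ccccc3)cc(OCc3ccccc3)cc2O[C@@H]1c1ccc(OCc2ccccc2)c(OCc2ccccc2)c1 | intermediate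
10 | 5,7,3',4'-tetra-O-benzylepicatechin-(4β→6)-8-bromo-3,5,7,3',4'-penta-O-benzylcatechin | O[C@@H]1[C@@H](c2c(OCc3ccccc3)c(Br)c3c(c2OCc2ccccc2)C[C@H](OCc2ccccc2)[C@@H](c2ccc(OCc4ccccc4)c(OCc4ccccc4)c2)O3)c2c(OCc3ccccc3)cc(OCc3ccccc3)cc2O[C@@H]1c1ccc(OCc2ccccc2)c(OCc2ccccc2)c1 | intermediate
11 | (−)-epicatechin, (2R,3R) | Oc1cc(O)c2c(c1)O[C@H](c1ccc(O)c(O)c1)[C@H](O)C2 | starting material
12 | 5,7,3',4'-tetra-O-benzylepicatechin, (2R,3R) | O[C@@H]1Cc2c(OCc3ccccc3)cc(OCc3ccccc3)cc2O[C@@H]1c1ccc(OCc2ccccc2)c(OCc2ccccc2)c1 | intermediate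
13 | (2R,3R,4S)-4-(2-ethoxyethoxy)-5,7,3',4'-tetra-O-benzylflavan-3-ol | O[C@@H]1[C@@H](OCCOCC)c2c(OCc3ccccc3)cc(OCc3ccccc3)cc2O[C@@H]1c1ccc(OCc2ccccc2)c(OCc2ccccc2)c1 | intermediate
14 | (2R,3R)-3-hydroxy-5,7,3',4'-tetra-O-benzylflavan-4-ylium triflate (not isolated) | O[C@@H]1[CH+]c2c(OCc3ccccc3)cc(OCc3ccccc3)cc2O[C@@H]1c1ccc(OCc2ccccc2)c(OCc2ccccc2)c1.[O-]S(=O)(=O)C(F)(F)F | intermediate
15 | 5,7,3',4'-tetra-O-benzylepicatechin-(4β→8)-5,7,3',4'-tetra-O-benzylepicatechin-(4β→6)-8-bromo-3,5,7,3',4'-penta-O-benzylcatechin | O[C@@H]1[C@@H](c2c(OCc3ccccc3)cc(OCc3ccccc3)c3c2O[C@H](c2ccc(OCc4ccccc4)c(OCc4ccccc4)c2)[C@H](O)[C@H]3c2c(OCc3ccccc3)c(Br)c3c(c2OCc2ccccc2)C[C@H](OCc2ccccc2)[C@@H](c2ccc(OCc4ccccc4)c(OCc4ccccc4)c2)O3)c2c(OCc3ccccc3)cc(OCc3ccccc3)cc2O[C@@H]1c1ccc(OCc2ccccc2)c(OCc2ccccc2)c1 | intermediate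
16 | arecatannin B1 | Oc1cc(O)c2c(c1)O[C@H](c1ccc(O)c(O)c1)[C@H](O)[C@H]2c1c(O)cc(O)c2c1O[C@H](c1ccc(O)c(O)c1)[C@H](O)[C@H]2c1c(O)cc2c(c1O)C[C@H](O)[C@@H](c1ccc(O)c(O)c1)O2 | target

**Step count and risks**
Total steps: 11. Longest linear sequence: 7 (steps 1, 4, 5, 6, 7, 10, 11).

Steps most likely to fail:

Step 7. The formyl group may react otherwise than by migration of C2: a hydride shift followed by aromatisation to a benzofuran, direct hydroxyalkylation of 4 at the formyl carbon, or loss of facial control at the formyl group leading into the 2,3-trans series. Fallback with known chemistry: ether 13, made anyway for step 10, is ionised with Me3SiOSO2CF3 (CH2Cl2, −78 °C) in the presence of excess 4, and Friedel–Crafts attack of C6 of 4 on the β face gives dimer 10 directly. This fallback sets out from 13 and 4 and returns at 10 without any new compound. The middle unit then comes from (−)-epicatechin and the ring expansion is given up.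

Step 6. Ethyl transfer from aluminium to the new aldehyde, migration of O1 or epoxide closure in place of C4a migration, or ring opening of the β-aryloxy aldehyde may erode the step. Fallback from 5: the mesylate is solvolysed in aqueous 1,4-dioxane buffered with CaCO3. Ring A should assist ionisation by participation of C4a, and water should open the bridged ion at the primary carbon (former C4) to give the ring-contracted alcohol [(2S,3R)-4,6-bis(benzyloxy)-2-[3,4-bis(benzyloxy)phenyl]-2,3-dihydro-1-benzofuran-3-yl]methanol F1. Oxidation with Dess–Martin periodinane/NaHCO3 converts it to 8, where the route is rejoined.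

Step 10. Self-alkylation of the electrophile through its own C8, and over-alkylation of the product, may compete with the wanted C8 attack on 10. Fallback from 13: NBS (CH2Cl2, −40 °C) brominates C8 to give (2R,3R,4S)-8-bromo-4-(2-ethoxyethoxy)-5,7,3',4'-tetra-O-benzylflavan-3-ol F2, which cannot alkylate itself at its most reactive position and can be used in excess. Coupling of F2 with 10 (Me3SiOSO2CF3, CH2Cl2, −78 °C) gives the dibromo protected trimer F3. The conditions of step 11 (H2, Pd(OH)2/C, Et3N) remove both bromine atoms with the benzyl groups, so the route is rejoined at 16.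

**Further compounds**
F0 | step 7 | none | none
F1 | step 6 | [(2S,3R)-4,6-bis(benzyloxy)-2-[3,4-bis(benzyloxy)phenyl]-2,3-dihydro-1-benzofuran-3-yl]methanol | OC[C@@H]1[C@@H](c2ccc(OCc3ccccc3)c(OCc3ccccc3)c2)Oc2cc(OCc3ccccc3)cc(OCc3ccccc3)c21
F2 | step 10 | (2R,3R,4S)-8-bromo-4-(2-ethoxyethoxy)-5,7,3',4'-tetra-O-benzylflavan-3-ol | O[C@@H]1[C@@H](OCCOCC)c2c(OCc3ccccc3)cc(OCc3ccccc3)c(Br)c2O[C@@H]1c1ccc(OCc2ccccc2)c(OCc2ccccc2)c1
F3 | step 10 | 8-bromo-5,7,3',4'-tetra-O-benzylepicatechin-(4β→8)-5,7,3',4'-tetra-O-benzylepicatechin-(4β→6)-8-bromo-3,5,7,3',4'-penta-O-benzylcatechin | O[C@@H]1[C@@H](c2c(OCc3ccccc3)cc(OCc3ccccc3)c3c2O[C@H](c2ccc(OCc4ccccc4)c(OCc4ccccc4)c2)[C@H](O)[C@H]3c2c(OCc3ccccc3)c(Br)c3c(c2OCc2ccccc2)C[C@H](OCc2ccccc2)[C@@H](c2ccc(OCc4ccccc4)c(OCc4ccccc4)c2)O3)c2c(OCc3ccccc3)cc(OCc3ccccc3)c(Br)c2O[C@@H]1c1ccc(OCc2ccccc2)c(OCc2ccccc2)c1
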